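**Retrosynthetic overview**

1. The target comes from one acid treatment that removes two aryl MOM ethers and one TBS ether from the fully assembled C17-resorcinol; nothing else follows the key step.
2. Key disconnection: the bond between vinylic C9' and allylic C10' (chain numbered from the ring). A (Z)-alkenylcuprate is alkylated at C9' by a primary iodide carrying the protected (S)-carbinol. The alkenylcuprate is made in the same flask by syn-carbocupration of acetylene with the cuprate of a 7-arylheptyl iodide (C7'–C8' bond), so aryl-C7, C2 and C8 units are joined in one operation.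
3. Enabling feature: the cis C8'=C9' double bond is a bare CH=CH unit flanked by two unbranched CH2 groups (C7' and C10'). It is acetylene inserted syn between two primary alkyl termini, seven CH2 groups from the benzene-1,3-diol ring and five CH2 groups from the C15' carbinol, so neither functional end interferes.
4. Fragments: the aryl iodide from 5-bromoresorcinol (MOM protection, B-alkyl Suzuki–Miyaura coupling with 7-bromohept-1-ene, Finkelstein). The carbinol iodide from (S)-2-ethyloxirane, which supplies the C15' stereocenter (copper-catalysed opening with 4-chlorobutyl Grignard, TBS protection, Finkelstein).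
5. Ring formation: none. The only ring, the benzene-1,3-diol ring, is bought as 5-bromoresorcinol.

Key step: step 7

Remark: the SMILES is read as 5-[(8Z,15S)-15-hydroxyheptadec-8-en-1-yl]benzene-1,3-diol; 5-bromobenzene-1,3-diol, 7-bromohept-1-ene, (S)-2-ethyloxirane, 1-bromo-4-chlorobutane and acetylene are taken as commercially available.

**Route**

Step 1
Reactants: 1 5-bromobenzene-1,3-diol
Product: 2 1-bromo-3,5-bis(methoxymethoxy)benzene
Conditions: NaH (2.5 equiv), MOMCl (2.5 equiv), DMF, 0 °C to rt
Reagents that add atoms: chloromethyl methyl ether (MOMCl), COCCl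
Why: Double Williamson etherification of the sodium phenoxides masks both acidic O–H groups as acetals that should tolerate the organolithium and cuprate chemistry of step 7 and fall off with mild acid.

Step 2
Reactants: 3 7-bromohept-1-ene; 2 1-bromo-3,5-bis(methoxymethoxy)benzene
Product: 5 1-(7-bromoheptyl)-3,5-bis(methoxymethoxy)benzene, via B-(7-bromoheptyl)-9-BBN 4 (not isolated)
Conditions: 9-BBN, THF, 0 °C to rt; then 2, Pd(dppf)Cl2 (5 mol%), aq K3PO4 (3 equiv), DMF, 50 °C
Reagents that add atoms: none
Why: Anti-Markovnikov hydroboration of the terminal alkene followed by B-alkyl Suzuki–Miyaura coupling attaches the C1'–C7' tether, since Pd(dppf)Cl2 inserts into the aryl C–Br bond but not into the primary alkyl C–Br bond and the dppf ligand suppresses β-hydride elimination.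

Step 3
Reactants: 5 1-(7-bromoheptyl)-3,5-bis(methoxymethoxy)benzene
Product: 6 1-(7-iodoheptyl)-3,5-bis(methoxymethoxy)benzene
Conditions: NaI (3 equiv), acetone, reflux
Reagents that add atoms: sodium iodide, [Na+].[I-]
Why: Finkelstein SN2 halide exchange, driven by precipitation of NaBr, gives the primary iodide needed for clean iodine–lithium exchange.

Step 4
Reactants: 7 (S)-2-ethyloxirane; 8 1-bromo-4-chlorobutane
Product: 10 (3S)-8-chlorooctan-3-ol, via 4-chlorobutylmagnesium bromide 9 (not isolated)
Conditions: 8, Mg, THF, 0–20 °C; then CuI (10 mol%), 7, THF, −30 to 0 °C; 1 M HCl work-up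
Reagents that add atoms: none
Why: Magnesium inserts selectively into the C–Br bond, and the copper-catalysed SN2 opening of the monosubstituted epoxide by the primary Grignard reagent occurs at the unsubstituted CH2, so the C15' stereocenter is taken unchanged as (S) from the chiral pool.

Step 5
Reactants: 10 (3S)-8-chlorooctan-3-ol
Product: 11 tert-butyl{[(3S)-8-chlorooctan-3-yl]oxy}dimethylsilane
Conditions: TBSCl (1.2 equiv), imidazole (2.5 equiv), DMF, rt
Reagents that add atoms: tert-butyldimethylsilyl chloride (TBSCl), CC(C)(C)[Si](C)(C)Cl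
Why: Standard silylation of the secondary alcohol gives an ether that is inert to the cuprate alkylation medium and is cleaved in the same acid step as the MOM groups.

Step 6
Reactants: 11 tert-butyl{[(3S)-8-chlorooctan-3-yl]oxy}dimethylsilane
Product: 12 tert-butyl{[(3S)-8-iodooctan-3-yl]oxy}dimethylsilane
Conditions: NaI (5 equiv), butan-2-one, reflux
Reagents that add atoms: sodium iodide, [Na+].[I-]
Why: Finkelstein exchange of the primary chloride provides the reactive primary iodide electrophile, while the secondary TBS ether and the remote stereocenter are untouched.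

Step 7
Reactants: 6 1-(7-iodoheptyl)-3,5-bis(methoxymethoxy)benzene; 12 tert-butyl{[(3S)-8-iodooctan-3-yl]oxy}dimethylsilane; 13 acetylene
Product: 17 tert-butyl({(3S,9Z)-17-[3,5-bis(methoxymethoxy)phenyl]heptadec-9-en-3-yl}oxy)dimethylsilane, via alkyllithium 14 (not isolated), via lithium dialkylcuprate 15 (not isolated), via lithium (Z)-dialkenylcuprate 16 (not isolated)
Conditions: 6 (2 equiv), t-BuLi (4 equiv), Et2O/pentane, −78 °C; CuBr·SMe2 (1 equiv), Et2O, −45 °C; HC≡CH 13 (2 equiv, metered), −50 to −25 °C; then 12 (slightly less than 2 equiv), HMPA, P(OEt)3, THF, −40 °C to rt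
Reagents that add atoms: none
Why: Iodine–lithium exchange turns 6 into the primary alkyllithium 14, two of which combine with CuBr·SMe2 to the Gilman cuprate 15; each alkyl–copper bond then adds syn across one molecule of acetylene (four-centre carbocupration), so that C7' and copper are cis on the new C8'=C9' bond of 16, and this alkenyl–copper bond is finally alkylated at C9' with retention by the primary iodide 12 once THF, HMPA and P(OEt)3 are added, which forms the C9'–C10' bond. The closest known reaction type is the carbocupration of acetylene by lithium dialkylcuprates followed by alkylation of the resulting (Z)-dialkenylcuprate with functionalised primary alkyl iodides, the classical assembly of (Z)-alkene insect pheromones from two alkyl halides and acetylene. No ring is closed and no stereocenter is created: the only stereogenic element formed is the C8'=C9' double bond, whose Z geometry is dictated by the concerted syn addition and by the configurational stability of alkenylcopper species below 0 °C, while the C15' stereocenter sits five CH2 groups from the reacting carbon and is carried through as its TBS ether. The step needs (a) single insertion of acetylene, secured by metering two equivalents of gas per copper in Et2O below −25 °C, where addition outruns both deprotonation of acetylene and a second insertion, (b) halogen–metal exchange in preference to ortho-lithiation of the bis-MOM ring, secured by the much faster exchange at −78 °C and the low basicity of the cuprate once formed, and (c) substitution rather than elimination at 12, secured by its unbranched primary iodide.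

Step 8
Reactants: 17 tert-butyl({(3S,9Z)-17-[3,5-bis(methoxymethoxy)phenyl]heptadec-9-en-3-yl}oxy)dimethylsilane
Product: 18 Hansfordiol G, 5-[(8Z,15S)-15-hydroxyheptadec-8-en-1-yl]benzene-1,3-diol
Conditions: HCl (1 M in MeOH), 45 °C
Reagents that add atoms: none
Why: Acid-catalysed transacetalisation of both aryl MOM ethers to methanol and methanolysis of the TBS ether should occur in one operation, while the isolated cis-alkene and the secondary carbinol stereocenter are stable to dilute methanolic HCl.

**Compound list**

1 | 5-bromobenzene-1,3-diol (5-bromoresorcinol) | Oc1cc(O)cc(Br)c1 | starting material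
2 | 1-bromo-3,5-bis(methoxymethoxy)benzene | COCOc1cc(Br)cc(OCOC)c1 | intermediate
3 | 7-bromohept-1-ene | C=CCCCCCBr | starting material
4 | 9-(7-bromoheptyl)-9-borabicyclo[3.3.1]nonane (B-(7-bromoheptyl)-9-BBN) | BrCCCCCCCB1C2CCCC1CCC2 | intermediate
5 | 1-(7-bromoheptyl)-3,5-bis(methoxymethoxy)benzene | COCOc1cc(CCCCCCCBr)cc(OCOC)c1 | intermediate
6 | 1-(7-iodoheptyl)-3,5-bis(methoxymethoxy)benzene | COCOc1cc(CCCCCCCI)cc(OCOC)c1 | intermediate
7 | (S)-2-ethyloxirane ((S)-1,2-epoxybutane) | CC[C@H]1CO1 | starting material
8 | 1-bromo-4-chlorobutane | ClCCCCBr | starting material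
9 | 4-chlorobutylmagnesium bromide | ClCCCC[Mg]Br | intermediate
10 | (3S)-8-chlorooctan-3-ol | CC[C@H](O)CCCCCCl | intermediate
11 | tert-butyl{[(3S)-8-chlorooctan-3-yl]oxy}dimethylsilane | CC[C@H](O[Si](C)(C)C(C)(C)C)CCCCCCl | intermediate
12 | tert-butyl{[(3S)-8-iodooctan-3-yl]oxy}dimethylsilane | CC[C@H](O[Si](C)(C)C(C)(C)C)CCCCCI | intermediate
13 | acetylene | C#C | starting material
14 | {7-[3,5-bis(methoxymethoxy)phenyl]heptyl}lithium | [Li]CCCCCCCc1cc(OCOC)cc(OCOC)c1 | intermediate
15 | lithium bis{7-[3,5-bis(methoxymethoxy)phenyl]heptyl}cuprate | [Li+].COCOc1cc(CCCCCCC[Cu-]CCCCCCCc2cc(OCOC)cc(OCOC)c2)cc(OCOC)c1 | intermediate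
16 | lithium bis{(1Z)-9-[3,5-bis(methoxymethoxy)phenyl]non-1-en-1-yl}cuprate | [Li+].COCOc1cc(CCCCCCC/C=C\[Cu-]/C=C\CCCCCCCc2cc(OCOC)cc(OCOC)c2)cc(OCOC)c1 | intermediate
17 | tert-butyl({(3S,9Z)-17-[3,5-bis(methoxymethoxy)phenyl]heptadec-9-en-3-yl}oxy)dimethylsilane | CC[C@H](O[Si](C)(C)C(C)(C)C)CCCCC/C=C\CCCCCCCc1cc(OCOC)cc(OCOC)c1 | intermediate
18 | Hansfordiol G, 5-[(8Z,15S)-15-hydroxyheptadec-8-en-1-yl]benzene-1,3-diol | CC[C@H](O)CCCCC/C=C\CCCCCCCc1cc(O)cc(O)c1 | target

**Step count and risks**

Total step count: 8. Longest linear sequence: 5 steps (1 → 2 → 5 → 6 → 17 → 18, or equally 7 → 10 → 11 → 12 → 17 → 18).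

Step 7 is the riskiest. Ortho-metalation of the bis-MOM ring by t-BuLi or by the alkyllithium may compete before transmetalation to copper. Acetylene may be taken up incompletely or inserted twice. Alkylation of the second alkenyl–copper bond may be slow, so that part of the alkenyl fragment ends as the protonated terminal alkene. The fallback sets out from 6 and comes back at 17, forming the same C9'–C10' bond at the alkyne oxidation level. Iodide 6 is treated with lithium acetylide–ethylenediamine complex in DMSO to give 1-(non-8-yn-1-yl)-3,5-bis(methoxymethoxy)benzene F1. Deprotonation with n-BuLi in THF at −78 °C gives {9-[3,5-bis(methoxymethoxy)phenyl]non-1-yn-1-yl}lithium F2, which is alkylated with iodide 12 in THF/DMPU to give tert-butyl({(3S)-17-[3,5-bis(methoxymethoxy)phenyl]heptadec-9-yn-3-yl}oxy)dimethylsilane F3. Semihydrogenation over Lindlar catalyst (Pd/CaCO3 poisoned with Pb(OAc)2, quinoline, H2) should then give 17.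

Step 4 is next. Wurtz-type self-coupling may occur while the chloro-Grignard reagent forms, and magnesium halide may open the epoxide to a bromohydrin in competition with the copper-catalysed C–C bond formation. The fallback sets out from 7 and comes back at 12. Epoxide 7 is opened with commercial but-3-enylmagnesium bromide and catalytic CuI to give (3S)-oct-7-en-3-ol F4, which is silylated (TBSCl, imidazole) to tert-butyldimethyl{[(3S)-oct-7-en-3-yl]oxy}silane F5. Hydroboration with 9-BBN gives 9-{(6S)-6-[(tert-butyldimethylsilyl)oxy]octyl}-9-borabicyclo[3.3.1]nonane F6, which is oxidised in the same flask (NaOH, H2O2) to (6S)-6-[(tert-butyldimethylsilyl)oxy]octan-1-ol F7. Appel iodination (I2, PPh3, imidazole, CH2Cl2) then gives 12.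

Step 2 is third. Oxidative addition into the electron-rich aryl bromide may be slow, leaving time for protodeboronation or β-hydride elimination, and the primary bromide may be partly lost by substitution in the basic aqueous medium. The fallback sets out from 2 and comes back at 6. Sonogashira coupling of 2 with hept-6-yn-1-ol (Pd(PPh3)2Cl2, CuI, Et3N, 60 °C) gives 7-[3,5-bis(methoxymethoxy)phenyl]hept-6-yn-1-ol F8. Hydrogenation (H2, Pd/C, EtOAc) gives 7-[3,5-bis(methoxymethoxy)phenyl]heptan-1-ol F9, and Appel iodination (I2, PPh3, imidazole) gives 6 directly.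

**Further compounds**

F1 | step 7 | 1-(non-8-yn-1-yl)-3,5-bis(methoxymethoxy)benzene | C#CCCCCCCCc1cc(OCOC)cc(OCOC)c1
F2 | step 7 | {9-[3,5-bis(methoxymethoxy)phenyl]non-1-yn-1-yl}lithium | [Li]C#CCCCCCCCc1cc(OCOC)cc(OCOC)c1
F3 | step 7 | tert-butyl({(3S)-17-[3,5-bis(methoxymethoxy)phenyl]heptadec-9-yn-3-yl}oxy)dimethylsilane | CC[C@H](O[Si](C)(C)C(C)(C)C)CCCCCC#CCCCCCCCc1cc(OCOC)cc(OCOC)c1
F4 | step 4 | (3S)-oct-7-en-3-ol | CC[C@H](O)CCCC=C
F5 | step 4 | tert-butyldimethyl{[(3S)-oct-7-en-3-yl]oxy}silane | CC[C@H](O[Si](C)(C)C(C)(C)C)CCCC=C
F6 | step 4 | 9-{(6S)-6-[(tert-butyldimethylsilyl)oxy]octyl}-9-borabicyclo[3.3.1]nonane | CC[C@H](O[Si](C)(C)C(C)(C)C)CCCCCB1C2CCCC1CCC2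
F7 | step 4 | (6S)-6-[(tert-butyldimethylsilyl)oxy]octan-1-ol | CC[C@H](O[Si](C)(C)C(C)(C)C)CCCCCO
F8 | step 2 | 7-[3,5-bis(methoxymethoxy)phenyl]hept-6-yn-1-ol | OCCCCCC#Cc1cc(OCOC)cc(OCOC)c1
F9 | step 2 | 7-[3,5-bis(methoxymethoxy)phenyl]heptan-1-ol | OCCCCCCCc1cc(OCOC)cc(OCOC)c1
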